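**Plan**
- Retrosynthesis: the two benzyl O–C bonds are cut first, then the C3–O bond (back to a C3–H flavone). Ring C is then opened at C4a–C4, C4–C3 and O1–C2.
- Enabling feature: C4 is a single carbonyl carbon lying between C4a of ring A and C3, and O1 sits on C8a next to C4a. Ring C is therefore an ortho-iodophenol (iodine at C4a, hydroxyl at C8a) plus carbon monoxide plus an arylacetylene that carries C3, C2 and ring B.
- Forward, ring A: 5-hydroxyvanillin is dressed by selective benzylation and MOM protection, its formyl carbon is exchanged for oxygen by Baeyer–Villiger oxidation, and iodine is placed by MOM-directed lithiation.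
- Forward, ring B: 2,3,4-trimethoxybenzaldehyde is homologated to the terminal alkyne.
- Ring C is the only ring formed (step 8). Then C3–H is converted to C3–OMe and the benzyl groups are removed.
- Stereochemistry: the target is achiral. Regiochemistry of ring A is fixed by the position of the iodine and the single free phenol.

Key step: step 8

Remark: the 5,8-hydroquinone of the target is assumed to be air-sensitive in solution, so the last step is worked up under argon.

**Route**

Step 1
Reactants: 1 3,4-dihydroxy-5-methoxybenzaldehyde (5-hydroxyvanillin)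
Product: 2 4-(benzyloxy)-3-hydroxy-5-methoxybenzaldehyde
Conditions: BnBr (1.05 equiv), Li2CO3, DMF, 45 °C
Reagents that add atoms: benzyl bromide, BrCc1ccccc1
Why: Williamson etherification under weak-base control, in which only the 4-OH (para to the formyl group and so the more acidic phenol) is ionised by Li2CO3 and benzylated.

Step 2
Reactants: 2 4-(benzyloxy)-3-hydroxy-5-methoxybenzaldehyde
Product: 3 4-(benzyloxy)-3-methoxy-5-(methoxymethoxy)benzaldehyde
Conditions: MOMCl, iPr2NEt, CH2Cl2, 0 °C → rt
Reagents that add atoms: chloromethyl methyl ether, COCCl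
Why: O-alkylation of the remaining phenol with an α-chloro ether (MOM ether formation) masks the future O1 as the group that will later direct ortho-lithiation.

Step 3
Reactants: 3 4-(benzyloxy)-3-methoxy-5-(methoxymethoxy)benzaldehyde
Product: 5 4-(benzyloxy)-3-methoxy-5-(methoxymethoxy)phenol, via aryl formate 4 (not isolated)
Conditions: mCPBA, CH2Cl2, 0 °C → rt; then K2CO3 (cat.), MeOH, rt
Reagents that add atoms: 3-chloroperbenzoic acid, OOC(=O)c1cccc(Cl)c1
Why: Baeyer–Villiger oxidation of an electron-rich benzaldehyde, in which the aryl group (activated by the para benzyloxy oxygen) migrates to give formate 4, which is methanolysed to the phenol.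

Step 4
Reactants: 5 4-(benzyloxy)-3-methoxy-5-(methoxymethoxy)phenol
Product: 6 2,5-bis(benzyloxy)-1-methoxy-3-(methoxymethoxy)benzene
Conditions: BnBr, K2CO3, DMF, rt
Reagents that add atoms: benzyl bromide, BrCc1ccccc1
Why: Williamson ether synthesis on the only free phenol.

Step 5
Reactants: 6 2,5-bis(benzyloxy)-1-methoxy-3-(methoxymethoxy)benzene
Product: 8 1,4-bis(benzyloxy)-2-iodo-5-methoxy-3-(methoxymethoxy)benzene, via aryllithium 7 (not isolated)
Conditions: n-BuLi, THF, −20 → 0 °C; then I2, THF, −78 °C → rt
Reagents that add atoms: iodine, II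
Why: Directed ortho-metalation, in which the MOM ether out-directs the methyl ether so that n-BuLi removes the hydrogen flanked by OMOM and OBn in preference to the one between OBn and OMe, and iodine traps aryllithium 7.

Step 6
Reactants: 8 1,4-bis(benzyloxy)-2-iodo-5-methoxy-3-(methoxymethoxy)benzene
Product: 9 3,6-bis(benzyloxy)-2-iodo-5-methoxyphenol
Conditions: HCl (cat.), MeOH, 45 °C
Reagents that add atoms: none
Why: Acid-catalysed acetal exchange (MOM cleavage) frees the phenol, while benzyl ethers, methyl ether and aryl iodide are inert to dilute HCl in methanol.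

Step 7
Reactants: 10 2,3,4-trimethoxybenzaldehyde
Product: 11 1-ethynyl-2,3,4-trimethoxybenzene
Conditions: Ohira–Bestmann reagent, K2CO3, MeOH, rt
Reagents that add atoms: dimethyl (1-diazo-2-oxopropyl)phosphonate, COP(=O)(OC)C(=[N+]=[N-])C(C)=O
Why: Ohira–Bestmann variant of the Seyferth–Gilbert homologation, in which the diazomethylphosphonate anion formed in situ olefinates the non-enolisable aldehyde and the diazoalkene loses N2 with 1,2-hydrogen shift to the terminal alkyne.

Step 8
Reactants: 9 3,6-bis(benzyloxy)-2-iodo-5-methoxyphenol; 11 1-ethynyl-2,3,4-trimethoxybenzene; 12 carbon monoxide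
Product: 15 5,8-bis(benzyloxy)-7-methoxy-2-(2,3,4-trimethoxyphenyl)-4H-chromen-4-one, via ynone 13 (not isolated), via β-aminoenone 14 (not isolated)
Conditions: PdCl2(PPh3)2 (5 mol %), CO (20 bar), Et2NH, 120 °C, autoclave
Reagents that add atoms: none
Why: PdCl2(PPh3)2 is reduced in situ to zerovalent palladium, which inserts into the C–I bond of 9; CO insertion gives an aroylpalladium iodide, and transfer of the acetylide formed from 11 and Et2NH followed by reductive elimination forms the C4a–C4 and C4–C3 bonds as ynone 13. Diethylamine then adds to the ynone to give β-aminoenone 14, and the ortho phenol attacks C2 in a 6-endo-trig addition–elimination that expels the amine and forms O1–C2, closing ring C. The closest known reaction type is the palladium-catalysed carbonylative Sonogashira annulation of ortho-iodophenols with terminal arylacetylenes to flavones. No stereocentre is created. The selectivities needed are carbonylative over direct coupling (which would lead on to a 2-arylbenzofuran) and six-membered flavone over five-membered aurone closure: CO pressure without copper lets CO insertion outrun acetylide transfer at the hindered, electron-rich arylpalladium, and the secondary amine turns the ynone into an enaminone whose only electrophilic site for the phenol is C2. In the substrate, the iodine at the future C4a and the single free hydroxyl at the future C8a (O5 and O8 being benzylated) leave one way to close, so the 5,7,8-oxygenation pattern cannot scramble.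

Step 9
Reactants: 15 5,8-bis(benzyloxy)-7-methoxy-2-(2,3,4-trimethoxyphenyl)-4H-chromen-4-one
Product: 18 5,8-bis(benzyloxy)-3-hydroxy-7-methoxy-2-(2,3,4-trimethoxyphenyl)-4H-chromen-4-one, via 3-lithioflavone 16 (not isolated), via flavonyl boronate 17 (not isolated)
Conditions: LiN(iPr)2, THF, −78 °C; B(OMe)3, −78 → 0 °C; then 30 % H2O2, AcOH, 0 °C → rt
Reagents that add atoms: hydrogen peroxide, OO
Why: Deprotonation of the C3–H of a flavone by LiN(iPr)2 (the vinylic hydrogen alpha to the C4 carbonyl is the most acidic C–H), borylation of the vinyllithium and organoborane oxidation with 1,2-migration from boron to oxygen install the 3-hydroxyl.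

Step 10
Reactants: 18 5,8-bis(benzyloxy)-3-hydroxy-7-methoxy-2-(2,3,4-trimethoxyphenyl)-4H-chromen-4-one
Product: 19 5,8-bis(benzyloxy)-3,7-dimethoxy-2-(2,3,4-trimethoxyphenyl)-4H-chromen-4-one
Conditions: MeI, K2CO3, acetone, reflux
Reagents that add atoms: iodomethane, CI
Why: Williamson O-methylation of the flavonol hydroxyl, the only acidic OH in the molecule.

Step 11
Reactants: 19 5,8-bis(benzyloxy)-3,7-dimethoxy-2-(2,3,4-trimethoxyphenyl)-4H-chromen-4-one
Product: 20 5,8-dihydroxy-3,7-dimethoxy-2-(2,3,4-trimethoxyphenyl)-4H-chromen-4-one (5,8-dihydroxy-3,7,2',3',4'-pentamethoxyflavone)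
Conditions: H2 (1 atm), Pd/C (10 %), EtOAc–MeOH, rt; work-up under argon
Reagents that add atoms: none
Why: Catalytic hydrogenolysis cleaves both benzyl aryl ethers, while the tetrasubstituted push–pull C2–C3 double bond and the methyl ethers should be untouched under one atmosphere of hydrogen.

**Compound list**

1 | 3,4-dihydroxy-5-methoxybenzaldehyde | COc1cc(C=O)cc(O)c1O | starting material
2 | 4-(benzyloxy)-3-hydroxy-5-methoxybenzaldehyde | COc1cc(C=O)cc(O)c1OCc1ccccc1 | intermediate
3 | 4-(benzyloxy)-3-methoxy-5-(methoxymethoxy)benzaldehyde | COCOc1cc(C=O)cc(OC)c1OCc1ccccc1 | intermediate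
4 | 4-(benzyloxy)-3-methoxy-5-(methoxymethoxy)phenyl formate | COCOc1cc(OC=O)cc(OC)c1OCc1ccccc1 | intermediate
5 | 4-(benzyloxy)-3-methoxy-5-(methoxymethoxy)phenol | COCOc1cc(O)cc(OC)c1OCc1ccccc1 | intermediate
6 | 2,5-bis(benzyloxy)-1-methoxy-3-(methoxymethoxy)benzene | COCOc1cc(OCc2ccccc2)cc(OC)c1OCc1ccccc1 | intermediate
7 | [3,6-bis(benzyloxy)-4-methoxy-2-(methoxymethoxy)phenyl]lithium | [Li]c1c(OCOC)c(OCc2ccccc2)c(OC)cc1OCc1ccccc1 | intermediate
8 | 1,4-bis(benzyloxy)-2-iodo-5-methoxy-3-(methoxymethoxy)benzene | COCOc1c(I)c(OCc2ccccc2)cc(OC)c1OCc1ccccc1 | intermediate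
9 | 3,6-bis(benzyloxy)-2-iodo-5-methoxyphenol | COc1cc(OCc2ccccc2)c(I)c(O)c1OCc1ccccc1 | intermediate
10 | 2,3,4-trimethoxybenzaldehyde | COc1ccc(C=O)c(OC)c1OC | starting material
11 | 1-ethynyl-2,3,4-trimethoxybenzene | C#Cc1ccc(OC)c(OC)c1OC | intermediate
12 | carbon monoxide | [C-]#[O+] | starting material
13 | 1-[3,6-bis(benzyloxy)-2-hydroxy-4-methoxyphenyl]-3-(2,3,4-trimethoxyphenyl)prop-2-yn-1-one | COc1ccc(C#CC(=O)c2c(O)c(OCc3ccccc3)c(OC)cc2OCc2ccccc2)c(OC)c1OC | intermediate
14 | 1-[3,6-bis(benzyloxy)-2-hydroxy-4-methoxyphenyl]-3-(diethylamino)-3-(2,3,4-trimethoxyphenyl)prop-2-en-1-one (push–pull alkene, geometry not fixed) | CCN(CC)C(=CC(=O)c1c(O)c(OCc2ccccc2)c(OC)cc1OCc1ccccc1)c1ccc(OC)c(OC)c1OC | intermediate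
15 | 5,8-bis(benzyloxy)-7-methoxy-2-(2,3,4-trimethoxyphenyl)-4H-chromen-4-one | COc1ccc(-c2cc(=O)c3c(OCc4ccccc4)cc(OC)c(OCc4ccccc4)c3o2)c(OC)c1OC | intermediate
16 | [5,8-bis(benzyloxy)-7-methoxy-4-oxo-2-(2,3,4-trimethoxyphenyl)-4H-chromen-3-yl]lithium | COc1ccc(-c2oc3c(OCc4ccccc4)c(OC)cc(OCc4ccccc4)c3c(=O)c2[Li])c(OC)c1OC | intermediate
17 | dimethyl [5,8-bis(benzyloxy)-7-methoxy-4-oxo-2-(2,3,4-trimethoxyphenyl)-4H-chromen-3-yl]boronate | COc1ccc(-c2oc3c(OCc4ccccc4)c(OC)cc(OCc4ccccc4)c3c(=O)c2B(OC)OC)c(OC)c1OC | intermediate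
18 | 5,8-bis(benzyloxy)-3-hydroxy-7-methoxy-2-(2,3,4-trimethoxyphenyl)-4H-chromen-4-one | COc1ccc(-c2oc3c(OCc4ccccc4)c(OC)cc(OCc4ccccc4)c3c(=O)c2O)c(OC)c1OC | intermediate
19 | 5,8-bis(benzyloxy)-3,7-dimethoxy-2-(2,3,4-trimethoxyphenyl)-4H-chromen-4-one | COc1ccc(-c2oc3c(OCc4ccccc4)c(OC)cc(OCc4ccccc4)c3c(=O)c2OC)c(OC)c1OC | intermediate
20 | 5,8-dihydroxy-3,7-dimethoxy-2-(2,3,4-trimethoxyphenyl)-4H-chromen-4-one | COc1ccc(-c2oc3c(O)c(OC)cc(O)c3c(=O)c2OC)c(OC)c1OC | target

**Count and risks**

Total step count: 11. Longest linear sequence: 10 steps (steps 1–6 and 8–11, from 1 to 20); the alkyne arm is one step.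

Steps most likely to fail:

1. Step 8 (key step). Oxidative addition into the doubly ortho-substituted, electron-rich C–I bond may be slow. The aroylpalladium may be captured by diethylamine to give an amide. Alkynylation may occur without CO uptake and lead on to a benzofuran, or the ynone may close to the five-membered aurone. Fallback, setting out from 6 and 11 and returning at 15: aryllithium 7, generated from 6 as in step 5, would be quenched with DMF to give 3,6-bis(benzyloxy)-4-methoxy-2-(methoxymethoxy)benzaldehyde F1. Addition of the lithium acetylide of 11 (n-BuLi, THF, −78 °C) should give racemic 1-[3,6-bis(benzyloxy)-4-methoxy-2-(methoxymethoxy)phenyl]-3-(2,3,4-trimethoxyphenyl)prop-2-yn-1-ol F2. Oxidation with MnO2 in CH2Cl2 should give 1-[3,6-bis(benzyloxy)-4-methoxy-2-(methoxymethoxy)phenyl]-3-(2,3,4-trimethoxyphenyl)prop-2-yn-1-one F3. HCl in MeOH would then free the phenol to ynone 13, and Et2NH in EtOH should close it through the same aminoenone pathway to 15.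

2. Step 9. Metalation may be incomplete or misdirected (benzylic deprotonation of the 5-benzyl ether, or addition of the amide base at C2), and the boronate may protodeboronate before it is oxidised. Fallback, setting out from 15 and returning at 18: epoxidation of the C2–C3 double bond with dimethyldioxirane in acetone–CH2Cl2 at 0 °C should give the racemic, cis-fused 2,3-epoxide 3,6-bis(benzyloxy)-4-methoxy-1a-(2,3,4-trimethoxyphenyl)-1a,7a-dihydro-7H-oxireno[2,3-b]chromen-7-one F4. A catalytic amount of TsOH in CH2Cl2 should then open it and tautomerise it to flavonol 18.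

3. Step 5. The benzylic CH2 groups may be metalated and undergo Wittig rearrangement, or lithiation may occur at the other ring hydrogen between OBn and OMe. Fallback, setting out from 6 and returning at 9: the MOM ether would be cleaved first (HCl, MeOH) to 2,5-bis(benzyloxy)-3-methoxyphenol F5. The free phenol would then be iodinated by electrophilic substitution with N-iodosuccinimide and a catalytic secondary amine (or the I2–morpholine complex) in CH2Cl2 at low temperature. The hydrogen-bonded N-iodoamine should deliver iodine ortho to the hydroxyl, and the para position is buttressed between OMe and OBn, which should give 9 directly.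

**Further compounds**

F1 | step 8 | 3,6-bis(benzyloxy)-4-methoxy-2-(methoxymethoxy)benzaldehyde | O=Cc1c(OCOC)c(OCc2ccccc2)c(OC)cc1OCc1ccccc1
F2 | step 8 | 1-[3,6-bis(benzyloxy)-4-methoxy-2-(methoxymethoxy)phenyl]-3-(2,3,4-trimethoxyphenyl)prop-2-yn-1-ol (racemic) | COCOc1c(C(O)C#Cc2ccc(OC)c(OC)c2OC)c(OCc2ccccc2)cc(OC)c1OCc1ccccc1
F3 | step 8 | 1-[3,6-bis(benzyloxy)-4-methoxy-2-(methoxymethoxy)phenyl]-3-(2,3,4-trimethoxyphenyl)prop-2-yn-1-one | COCOc1c(C(=O)C#Cc2ccc(OC)c(OC)c2OC)c(OCc2ccccc2)cc(OC)c1OCc1ccccc1
F4 | step 9 | 3,6-bis(benzyloxy)-4-methoxy-1a-(2,3,4-trimethoxyphenyl)-1a,7a-dihydro-7H-oxireno[2,3-b]chromen-7-one (racemic, cis-fused) | COc1ccc(C23OC2C(=O)c2c(OCc4ccccc4)cc(OC)c(OCc4ccccc4)c2O3)c(OC)c1OC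
F5 | step 5 | 2,5-bis(benzyloxy)-3-methoxyphenol | COc1cc(OCc2ccccc2)cc(O)c1OCc1ccccc1
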